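The 5 questions come down to 3 histories, since a plug in eta, unmixed, passes through the same time course as the closed flask gamma.

| setting | dusk | winter | dawn | summer | alpha | epsilon | eta | gamma |
|---|---|---|---|---|---|---|---|---|
| substrate | 20 mM | 13 mM | 30 mM | 20 mM | 20 mM | 20 mM (fed, over 4.00 d) | 20 mM | 20 mM |
| precatalyst | 0.40 mM | 0.40 mM | 0.40 mM | 0.20 mM | 0.40 mM | 0.40 mM | 0.40 mM | 0.40 mM |
| remark | run made earlier | run made earlier | run made earlier | run made earlier | a single well-mixed tank run continuously and read at steady state, 4.0 d in it on average | a stirred flask in which substrate is dosed at a steady rate over 4.00 d without added volume, worked up at 4.0 d | plug flow through a tube for 4.0 d, no back-mixing | everything together in a closed stirred flask, run for 4.0 d |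
| time |  |  |  |  |  | 4.0 d | 4.0 d | 4.0 d |

| run | time / d | target / % |
|---|---|---|
| dusk | 1.04 | 5.4 |
| dusk | 2.08 | 18.2 |
| dusk | 3.00 | 34.2 |
| dusk | 4.00 | 56.6 |
| winter | 0.500 | 2.5 |
| winter | 1.25 | 9.5 |
| winter | 2.50 | 37.3 |
| winter | 4.00 | 80.7 |
| dawn | 0.500 | 0.8 |
| dawn | 1.25 | 4.2 |
| dawn | 2.50 | 17.5 |
| dawn | 4.00 | 37.9 |
| summer | 0.333 | 0.6 |
| summer | 0.833 | 1.4 |
| summer | 1.67 | 5.8 |
| summer | 4.00 | 28.2 |

(scatter of a reading: 0.5 percentage points)

- the stated concentrations are those of everything mixed, before any reaction; amounts are the same in each set-up
- the feed brings no volume worth counting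
- the earlier runs were made in a closed, stirred flask

- the set-up with the highest amount of target at the outlet or at the end, in percent of the substrate put in ("none" if the first two lie within 2 percentage points) (alpha / epsilon / eta / gamma / none)
- amount of target at the outlet or at the end, in percent of the substrate put in, alpha
- amount of target at the outlet or at the end, in percent of the substrate put in, epsilon
- amount of target at the outlet or at the end, in percent of the substrate put in, eta
- amount of target at the outlet or at the end, in percent of the substrate put in, gamma

At 4.00 d, dusk holds 11.3 mM of target and dawn 11.4 mM, although dawn was charged with 30 mM against 20 mM. Summer, with half the precatalyst, makes half the target of dusk. The first estimate is therefore a zero-order rate proportional to catalyst. But such a rate gives a straight line, and the mean dusk rate climbs from 2.46 mM d⁻¹ around 1.56 d to 4.00 mM d⁻¹ around 3.04 d, nearly twice the time. If catalyst wakes first order with constant a, its awake fraction at time t is 1 − exp(−at), and the rate at doubled time over the rate at the first time is 1 + exp(−at). The readings then give a wake constant a of 0.301 d⁻¹.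

Integrating the awake fraction in closed form, the precatalyst charge of a closed flask has worked the equivalent of 1.68 d at full strength by 4.0 d: this awake time is Θ = t − (1 − exp(−at))/a. Yet winter reaches 10.5 mM at 4.00 d, less than dusk, so the rate falls at low substrate S. With a saturation constant K and a full-strength rate V at 0.40 mM precatalyst, the integrated rate for target P is P + K ln(charge/S) = VΘ. Dusk and winter share time and precatalyst, so setting them equal reads K as 1.02 mM, VΘ as 12.2 mM and V as 7.27 mM d⁻¹.

Gamma and eta repeat the dusk recipe, so the dusk reading of 56.6 % stands for them. In epsilon the feed of 5.00 mM d⁻¹ is more than V times the awake fraction at 2.00 d, 3.29 mM d⁻¹, and close to that product at the end, 5.09 mM d⁻¹. Substrate therefore accumulates in epsilon, but it starts near zero, and a rough allowance of one K off the dusk amount gives 51.4 %. Alpha raises an objection to Θ, because a tank holds mixed ages. With precatalyst entering in the feed and a mean residence time τ of 4.0 d, the awake fraction in the steady tank of alpha is aτ/(1 + aτ) = 0.547, so the awake time is 2.19 d, more than in the batch. The objection to that is that the tank works at its outlet substrate, but the balance charge − S = VΘS/(K + S), with this awake time as Θ, gives S = 6.33 mM, hence 68.3 % for alpha, more than the estimates for the other set-ups.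

The forecast gives 68 %, 52 %, 57 % and 57 % for alpha, epsilon, eta and gamma, naming alpha, on “slow first-order activation of the precatalyst”. The flasks give 70.4 %, 53.2 %, 55.7 % and 55.7 %, and alpha is best.

    substrate + free catalyst → catalyst intermediate A (k = 0.350 L mol⁻¹ s⁻¹)
    catalyst intermediate A → catalyst intermediate B (k = 8.20 × 10⁻⁴ s⁻¹)
    catalyst intermediate B ⇌ free catalyst + target (K = 1.10 M, k = 3.00 × 10⁻⁴ s⁻¹)
    2 substrate → homo dimer (k = 1.90 × 10⁻⁷ L mol⁻¹ s⁻¹)
    precatalyst → free catalyst (k = 3.10 × 10⁻⁶ s⁻¹)

The precatalyst has a half-life of 2.6 d by its waking step alone, longer than the 0.64 h of catalyst intermediate B by its forward step alone. The target of alpha stands at 1.26 times that of gamma, and the reckoned awake time of alpha at 1.30 times that of gamma. On epsilon left until 40.0 d, V times the awake time reaches 267 mM against a charge of 20 mM, and the flask holds 99.9 %.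

(The earlier runs and the new flask come from a simulation from invented constants; noise was put on by code.)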